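The earlier runs and the new flask are calculated for an exercise; noise was put on by code.

- The vessel was closed, stirred and isothermal, and in the south run substrate was down to 0.4% by 1.33 min, so I treated what followed as one change: target turning into isomer of the product B.

| flask | substrate | remark | time |
|---|---|---|---|
| south | 6.7 × 10⁻⁴ M | run made earlier |  |
| south-west | 0.0015 M | run made earlier |  |
| spring | 0.0010 M |  | 10 min |
| noon | 0.0010 M |  | 30 min |

| run | time / min | substrate / % | isomer of the product B / % | isomer of the product A / % | third product / % | target / % |
|---|---|---|---|---|---|---|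
| south | 0.833 | 5.1 | 3.5 | 23.9 | 11.0 | 54.1 |
| south | 1.33 | 0.4 | 2.8 | 25.8 | 12.9 | 56.5 |
| south | 2.00 | 0.2 | 6.7 | 24.9 | 15.4 | 55.3 |
| south | 4.00 | 0 | 13.1 | 25.6 | 12.4 | 48.4 |
| south | 6.00 | 0 | 18.5 | 26.6 | 14.2 | 44.4 |
| south | 10.0 | 1.2 | 29.2 | 26.0 | 14.3 | 33.1 |
| south-west | 0.833 | 5.6 | 2.0 | 25.3 | 11.7 | 56.5 |
| south-west | 1.33 | 0.8 | 2.3 | 26.8 | 14.4 | 60.3 |
| south-west | 2.00 | 1.4 | 5.6 | 25.8 | 13.1 | 57.4 |
| south-west | 4.00 | 0 | 2.5 | 26.5 | 12.6 | 52.9 |
| south-west | 6.00 | 0.6 | 9.9 | 23.4 | 13.3 | 53.3 |
| south-west | 10.0 | 2.4 | 13.3 | 25.8 | 12.9 | 48.1 |

(readings scatter by 1 percentage point)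

- which of these there is most of at the end, counted by the substrate in it, spring (third product / isomer of the product B / target / isomer of the product A)
- which of these there is most of at the end, counted by the substrate in it, noon (third product / isomer of the product B / target / isomer of the product A)
- how much there is at the end of the one of these that leads, in percent of the substrate charged: spring
- how much there is at the end of the one of these that leads, in percent of the substrate charged: noon

- the numbers in the tables scatter by 1 percentage point (one standard deviation)
- a reading or a percentage of target counts all its forms, free or not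

- Dividing the last amount of isomer of the product B by its time gave 1.96 × 10⁻⁵ M min⁻¹ in south and 2.00 × 10⁻⁵ M min⁻¹ in south-west, about equal although the charges differ, so I took the mean, r = 1.98 × 10⁻⁵ M min⁻¹, as a zero-order drain rate.
- Target plus isomer of the product B, the pool f, averaged 61.9% of the charge c at those last readings.
- I defined the crossing time tx, when a straight drain brings target and isomer of the product B level, as f·c/(2r), which for c = 0.0010 M is 15.7 min.
- On that line they cross at 30.9%, more than the 26.0% of isomer of the product A read in the south run at 10.0 min, so I compared each flask's time with tx.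
- Spring stopped earlier, at 10 min, so my line gave target 42.1%; noon stopped later, at 30 min, so it gave isomer of the product B 59.3%.
- The forecast named target at 41% and isomer of the product B at 52%, a noon figure lower than my line, and judged “That suggests a saturated, catalyst-like step, close to zero order”.
- The flask gave target at 41.0% in spring and isomer of the product B at 51.5% in noon, under this scheme:

    substrate ⇌ other conformer (K = 5.00, k = 0.0240 s⁻¹)
    substrate → target (k = 0.0370 s⁻¹)
    other conformer → isomer of the product A (k = 0.200 s⁻¹)
    other conformer ⇌ third conformer (K = 0.490, k = 0.780 s⁻¹)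
    third conformer → third product (k = 0.230 s⁻¹)
    crystals ⇌ target, rate k6*(cs6 - [target]) while solid is left; crystals form when [target] > cs6 (solubility = 0.0700 mM, k = 0.920 s⁻¹)
    target ⇌ isomer of the product B (K = 20.0, k = 0.00510 s⁻¹)

- Crystals, counted in target, stood at 34.1% in spring at 10.0 min and at 2.59% in noon at 30.0 min. Spring ended at 0.637 of tx and noon at 1.91 of it. The spring flask, left longer, brought target and isomer of the product B level at 16.0 min, against tx of 15.7 min, and at 40 min it held 57.8% of isomer of the product B and 3.21% of target.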